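(Readings and results were generated by integration with made-up constants, noise included.)

In the cedar run, product levelled at 92.3% of the substrate charged, and the reagent charged came to 92.5% of that substrate.

in all of them: substrate 0.40 M; free catalyst 4.4 mM

| run | reagent | remark | time |
|---|---|---|---|
| cedar | 0.37 M | run made earlier |  |
| elm | 0.49 M | run made earlier |  |
| birch | 0.54 M | run made earlier |  |
| east | 0.360 M |  | 3.0 h |
| south | 0.720 M |  | 3.0 h |

| run | time / min | substrate / % | product / % |
|---|---|---|---|
| cedar | 8.00 | 70.1 | 25.7 |
| cedar | 25.0 | 33.2 | 62.3 |
| cedar | 40.0 | 17.6 | 80.7 |
| cedar | 60.0 | 8.8 | 89.2 |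
| cedar | 90.0 | 7.6 | 92.3 |
| elm | 8.00 | 64.8 | 29.3 |
| elm | 15.0 | 42.6 | 51.8 |
| elm | 25.0 | 21.1 | 77.7 |
| elm | 50.0 | 0 | 100.9 |
| elm | 90.0 | 0.8 | 101.4 |
| birch | 8.00 | 64.2 | 30.2 |
| birch | 15.0 | 41.6 | 52.9 |
| birch | 25.0 | 17.6 | 82.8 |
| birch | 50.0 | 0 | 101.1 |
| birch | 90.0 | 1.0 | 99.1 |

(each reading ± 1 percentage point)

- amounts and yields of released group count idle adduct and crystals too
- given per volume of solution although it is solid: crystals
- what may be going on: reagent + free catalyst <-> catalyst intermediate A; catalyst intermediate A <-> catalyst intermediate B; catalyst intermediate B -> released group + catalyst intermediate C; substrate + catalyst intermediate C -> catalyst intermediate D; catalyst intermediate D -> free catalyst + product; substrate + released group <-> idle adduct; crystals <-> released group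

- part of the substrate that has reacted at the end, east
- part of the substrate that has reacted at the end, south
- what raising the concentration of reagent from its lowest to its highest value here does to the part of the substrate that has reacted (changes below 5 percentage points count as none) (it rises / no change / it falls)

What does one reagent molecule buy? Follow it. It binds free catalyst as catalyst intermediate A, turns into catalyst intermediate B and drops its released group, which leaves catalyst intermediate C. At the early forks it may turn back, and I count that as delay, not loss. Catalyst intermediate C then takes one substrate through catalyst intermediate D to one product and free catalyst. So, while substrate lasts, one reagent buys one product.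

What do you carry to the new flasks? The reagent charge as a fraction of the substrate charge, the reagent ceiling, with reagent as the limiting reagent wherever that fraction stays under the whole. For east it is 90.0%. For south it is 180%, so there substrate ends first and 44.4% of the reagent should stay over.

Does a run test the case above the whole? Yes: elm's ceiling is 122%, and its substrate read 0% at 50.0 min.

But cedar's balance misses 4.20% at 8.00 min. Is that a leak? I read it as substrate parked in idle adduct, since by 90.0 min the gap reads 0.100%, with a scatter of 1 percentage point.

And the time? Cedar's product read 92.3% at 90.0 min, and east gets twice that time.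

So my reckoning is east near 90.0%, south the whole charge, and a step of 10 points against a margin of 5 points.

The forecast gives 90% for east, 100% for south, and for the trend: it rises. Its ground: “Product levels off at the reagent charge.”

The flasks give 90.6% for east and 100% for south. On the trend the answer is: it rises, by 9.4 points.

    reagent + free catalyst ⇌ catalyst intermediate A (K = 130 M⁻¹, k = 0.290 M⁻¹ s⁻¹)
    catalyst intermediate A ⇌ catalyst intermediate B (K = 1.30, k = 0.350 s⁻¹)
    catalyst intermediate B → released group + catalyst intermediate C (k = 0.430 s⁻¹)
    substrate + catalyst intermediate C → catalyst intermediate D (k = 11.0 M⁻¹ s⁻¹)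
    catalyst intermediate D → free catalyst + product (k = 0.390 s⁻¹)
    substrate + released group ⇌ idle adduct, settled at all times (K = 2.60 M⁻¹)
    crystals ⇌ released group, rate k7*(cs7 - [released group]) while solid is left; crystals form when [released group] > cs7 (solubility = 25.0 mM, k = 0.0280 s⁻¹)

East's product of 90.0% stands at its ceiling of 90.0%, with reagent at 0%. South ends with substrate at 0% and 43.8% of its reagent free. The reagent charge is the main reason for the difference: south given east's reagent falls from 100% to 90.6%.

East's flask with 1.0 M of substrate has its ceiling lowered to 36.0%. It gives 36.0% product and 3.91% idle adduct, so 39.9% has reacted.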